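The runs stem from a simulated flask for substances that don't exist; the scatter is artificial.

2.28: that is the lead ratio of Saturday's run at its last reading, 20.0 h, meaning the fraction of the charge held by side product over the fraction held by other mono adduct and bis adduct together, a selectivity factor of a kind. We count the pair as one: in the readings the other mono adduct appears early and the bis adduct climbs after it.

| flask | substrate | reagent | remark | time |
|---|---|---|---|---|
| Saturday's | 0.50 M | 0.92 M | run made earlier |  |
| amber | 0.50 M | 1.20 M |  | 40 h |
| green | 0.50 M | 1.90 M |  | 40 h |
| blue | 0.50 M | 2.80 M |  | 40 h |

Saturday's run (percent of the substrate charged)

| time / h | side product / % | other mono adduct / % | substrate / % | single product / % | bis adduct / % |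
|---|---|---|---|---|---|
| 2.50 | 7.1 | 4.3 | 84.4 | 3.1 | 0.9 |
| 8.00 | 26.2 | 8.0 | 57.3 | 3.9 | 4.2 |
| 12.0 | 37.2 | 8.2 | 43.9 | 3.7 | 6.7 |
| 20.0 | 49.6 | 9.3 | 26.7 | 3.1 | 12.5 |

(readings scatter by 0.5 percentage points)

- percentages count the substrate that a species holds: one side product counts as two

1. which of these there is most of at the end, counted by the substrate in it, amber (single product / bis adduct / side product / other mono adduct / substrate)
2. which of these there is most of at the end, counted by the substrate in it, green (single product / bis adduct / side product / other mono adduct / substrate)
3. which of these there is most of at the end, counted by the substrate in it, blue (single product / bis adduct / side product / other mono adduct / substrate)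
4. how much there is at the end of the one of these that leads, in percent of the substrate charged: amber
5. how much there is at the end of the one of these that leads, in percent of the substrate charged: green
6. how much there is at the end of the one of these that leads, in percent of the substrate charged: blue

Turn the question round: for bis adduct to lead at the end, the lead ratio has to fall below one. In Saturday's flask at 20.0 h the gap was 28 percentage points, while substrate and single product together held 29.8%, so 97.0% of that remainder had to go the bis way for a tie. In Saturday's readings the gap was not closing with time either. From 8.00 h to 20.0 h in that run side product gained 23 points and the pair 9.6 points, a ratio of 2.44, though substrate fell from 57.3% to 26.7%.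

The danger is reagent. We suppose that single product may be caught by substrate or by reagent, and blue carries 3.04 times Saturday's reagent, the most of the three. If the whole pair grew by that factor, the lead ratio falls to 0.750, below one. But in Saturday's run at 2.50 h other mono adduct held 82.7% of the pair, and as an assumption we take that share as unmoved by reagent. Scaling the rest, our reckoning for blue is 1.68, still above one, or side product at 62.7% of a finished charge.

The forecast names side product, side product and side product for amber, green and blue, at 64% (58% to 70%), 62% (54% to 69%) and 57% (45% to 66%). Its ground: “Both routes are first order in reagent, so more reagent barely changes the split”. For blue its figure is lower than ours.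

    substrate + reagent → single product (k = 5.79 × 10⁻⁴ /M/min)
    substrate + reagent → other mono adduct (k = 3.74 × 10⁻⁴ /M/min)
    reagent + single product → bis adduct (k = 5.45 × 10⁻⁴ /M/min)
    reagent + other mono adduct → bis adduct (k = 0.00169 /M/min)
    substrate + single product → side product (k = 0.0236 /M/min)

Side product leads in amber at 63.2%, green at 59.5% and blue at 53.5%. Blue's lead ratio ends at 1.19, above one yet lower than our 1.68, with bis adduct at 44.8%. The main reason side product stops there in blue is the passing of substrate and reagent into other mono adduct: blue's run without that step holds 77.2% of side product against 53.5%. The neighbour of amber with 0.30 M of reagent, still holding 50.1% as substrate, stands at a lead ratio of 2.90.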